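**Retrosynthetic overview**
1. Target ⇒ one open-chain triphenolic 2-hydroxydeoxybenzoin carrying an aryl 1,1-dimethylpropargyl ether. Both oxygen rings are closed last, in one pot: enaminone annulation (pyranone ring C), then propargyl Claisen/[1,5]-H/oxa-6π (2H-pyran ring D).
2. Deoxybenzoin ⇒ Horner–Wittig olefination/hydrolysis between an A-ring N,P-acetal (acyl-anion equivalent) and a B-ring benzaldehyde; no cross-coupling is used.
3. B-ring aldehyde ⇐ 5-hydroxyvanillin (4-O-MOM, then 3-O-propargylation). A-ring N,P-acetal ⇐ 2,4-dihydroxybenzaldehyde, aniline and diphenyl phosphite.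
4. Ring order: benzene rings A and B are bought; rings C and D form together in the final step.

Assumption: the target has no stereocentre (it is achiral), so no enantiocontrol is needed; the only stereogenic intermediate (7) is used as the racemate and its stereocentre is destroyed in step 5.

Nothing here has been run; the conditions are proposals based on standard reaction types.

**Route**

Step 1
Reactants: 1 3,4-dihydroxy-5-methoxybenzaldehyde (5-hydroxyvanillin)
Product: 2 3-hydroxy-5-methoxy-4-(methoxymethoxy)benzaldehyde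
Conditions: MOMCl (1.05 equiv), K2CO3 (1.05 equiv), acetone, 0 °C → rt
Reagents that add atoms: chloromethyl methyl ether, COCCl
Why: Williamson-type O-alkylation in which one equivalent of weak base ionises only the more acidic 4-OH (para to CHO), so MOMCl caps O-4 and leaves the 3-OH free; no stereocentre.

Step 2
Reactants: 2 3-hydroxy-5-methoxy-4-(methoxymethoxy)benzaldehyde
Product: 3 3-methoxy-4-(methoxymethoxy)-5-[(2-methylbut-3-yn-2-yl)oxy]benzaldehyde
Conditions: 3-chloro-3-methylbut-1-yne (1.5 equiv), K2CO3, KI (cat.), CuI (cat.), acetone, 55 °C, N2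
Reagents that add atoms: 3-chloro-3-methylbut-1-yne, CC(C)(Cl)C#C
Why: Cu-catalysed propargylic etherification (Williamson type) of the single free phenol with the tertiary propargylic chloride installs the latent chromene unit on O-3, well below the Claisen temperature; no stereocentre.

Step 3
Reactants: 4 2,4-dihydroxybenzaldehyde
Product: 5 2,4-bis(methoxymethoxy)benzaldehyde
Conditions: NaH (2.4 equiv), DMF, 0 °C; MOMCl (2.4 equiv), 0 °C → rt
Reagents that add atoms: chloromethyl methyl ether, COCCl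
Why: Double Williamson O-alkylation of the bis-phenoxide masks both acidic OH groups for the carbanion chemistry of step 5; no stereocentre.

Step 4
Reactants: 5 2,4-bis(methoxymethoxy)benzaldehyde
Product: 7 diphenyl {[2,4-bis(methoxymethoxy)phenyl](phenylamino)methyl}phosphonate (racemic), via (E)-1-[2,4-bis(methoxymethoxy)phenyl]-N-phenylmethanimine 6 (not isolated)
Conditions: PhNH2 (1.0 equiv), i-PrOH, rt, 2 h; then (PhO)2P(O)H (1.05 equiv), rt, 16 h
Reagents that add atoms: aniline, Nc1ccccc1; diphenyl phosphite, O=[PH](Oc1ccccc1)Oc1ccccc1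
Why: Kabachnik–Fields reaction (imine formation, then Pudovik P–H addition) gives the N,P-acetal, an acyl-anion equivalent of the A-ring aldehyde; the new stereocentre is racemic and is erased in step 5.

Step 5
Reactants: 7 diphenyl {[2,4-bis(methoxymethoxy)phenyl](phenylamino)methyl}phosphonate; 3 3-methoxy-4-(methoxymethoxy)-5-[(2-methylbut-3-yn-2-yl)oxy]benzaldehyde
Product: 10 1-(2,4-dihydroxyphenyl)-2-{4-hydroxy-3-methoxy-5-[(2-methylbut-3-yn-2-yl)oxy]phenyl}ethan-1-one, via (Z)-N-(1-[2,4-bis(methoxymethoxy)phenyl]-2-{3-methoxy-4-(methoxymethoxy)-5-[(2-methylbut-3-yn-2-yl)oxy]phenyl}ethenyl)aniline 8 (not isolated), via 1-[2,4-bis(methoxymethoxy)phenyl]-2-{3-methoxy-4-(methoxymethoxy)-5-[(2-methylbut-3-yn-2-yl)oxy]phenyl}ethan-1-one 9 (not isolated)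
Conditions: Cs2CO3 (1.3 equiv), THF/i-PrOH 4:1, rt, 16 h; then 3 M aq. HCl, MeOH, 40 °C, 3 h
Reagents that add atoms: water, O
Why: Horner–Wittig olefination of the N,P-acetal carbanion with aldehyde 3 gives enamine 8 (Cs2CO3 is too weak to ethynylate the aldehyde), and dilute acid then hydrolyses the enamine to the ketone and cleaves the three phenolic MOM acetals while the tertiary propargyl ether is expected to survive; the stereocentre of 7 becomes sp2.

Step 6
Reactants: 10 1-(2,4-dihydroxyphenyl)-2-{4-hydroxy-3-methoxy-5-[(2-methylbut-3-yn-2-yl)oxy]phenyl}ethan-1-one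
Product: 13 7-hydroxy-3-(8-hydroxy-7-methoxy-2,2-dimethyl-2H-chromen-5-yl)-4H-chromen-4-one, via (E)-1-(2,4-dihydroxyphenyl)-3-(dimethylamino)-2-{4-hydroxy-3-methoxy-5-[(2-methylbut-3-yn-2-yl)oxy]phenyl}prop-2-en-1-one 11 (not isolated), via 7-hydroxy-3-{4-hydroxy-3-methoxy-5-[(2-methylbut-3-yn-2-yl)oxy]phenyl}-4H-chromen-4-one 12 (not isolated)
Conditions: Me2NCH(OMe)2 (1.3 equiv), DMF, 60 °C, 2 h; then 140 °C, 6 h, N2 sweep, same flask
Reagents that add atoms: N,N-dimethylformamide dimethyl acetal, COC(OC)N(C)C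
Why: Proposed new method: DMF-DMA condenses at the doubly activated CH2 to enaminone 11, whose 2-OH adds to the β-carbon and expels HNMe2 (the classical deoxybenzoin → isoflavone annulation), and on heating the aryl 1,1-dimethylpropargyl ether of 12 undergoes an aromatic propargyl Claisen [3,3] shift to its only free ortho carbon, a [1,5]-H shift and an oxa-6π electrocyclisation (the classical 2,2-dimethylchromene synthesis); running both closures in one flask on the unprotected triphenol is the untested part, the order of the two events does not matter because both paths converge on 13, and no stereocentre is formed.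

**Compound list**
1 | 3,4-dihydroxy-5-methoxybenzaldehyde (5-hydroxyvanillin) | COc1cc(C=O)cc(O)c1O | starting material
2 | 3-hydroxy-5-methoxy-4-(methoxymethoxy)benzaldehyde | COCOc1c(O)cc(C=O)cc1OC | intermediate
3 | 3-methoxy-4-(methoxymethoxy)-5-[(2-methylbut-3-yn-2-yl)oxy]benzaldehyde | COCOc1c(OC)cc(C=O)cc1OC(C)(C)C#C | intermediate
4 | 2,4-dihydroxybenzaldehyde | O=Cc1ccc(O)cc1O | starting material
5 | 2,4-bis(methoxymethoxy)benzaldehyde | COCOc1ccc(C=O)c(OCOC)c1 | intermediate
6 | (E)-1-[2,4-bis(methoxymethoxy)phenyl]-N-phenylmethanimine | COCOc1ccc(/C=N/c2ccccc2)c(OCOC)c1 | intermediate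
7 | diphenyl {[2,4-bis(methoxymethoxy)phenyl](phenylamino)methyl}phosphonate (racemic) | COCOc1ccc(C(Nc2ccccc2)P(=O)(Oc2ccccc2)Oc2ccccc2)c(OCOC)c1 | intermediate
8 | (Z)-N-(1-[2,4-bis(methoxymethoxy)phenyl]-2-{3-methoxy-4-(methoxymethoxy)-5-[(2-methylbut-3-yn-2-yl)oxy]phenyl}ethenyl)aniline (Z drawn; E/Z mixture and ketimine tautomer possible) | COCOc1ccc(/C(Nc2ccccc2)=C/c2cc(OC)c(OCOC)c(OC(C)(C)C#C)c2)c(OCOC)c1 | intermediate
9 | 1-[2,4-bis(methoxymethoxy)phenyl]-2-{3-methoxy-4-(methoxymethoxy)-5-[(2-methylbut-3-yn-2-yl)oxy]phenyl}ethan-1-one | COCOc1ccc(C(=O)Cc2cc(OC)c(OCOC)c(OC(C)(C)C#C)c2)c(OCOC)c1 | intermediate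
10 | 1-(2,4-dihydroxyphenyl)-2-{4-hydroxy-3-methoxy-5-[(2-methylbut-3-yn-2-yl)oxy]phenyl}ethan-1-one | COc1cc(CC(=O)c2ccc(O)cc2O)cc(OC(C)(C)C#C)c1O | intermediate
11 | (E)-1-(2,4-dihydroxyphenyl)-3-(dimethylamino)-2-{4-hydroxy-3-methoxy-5-[(2-methylbut-3-yn-2-yl)oxy]phenyl}prop-2-en-1-one | COc1cc(/C(=C\N(C)C)C(=O)c2ccc(O)cc2O)cc(OC(C)(C)C#C)c1O | intermediate
12 | 7-hydroxy-3-{4-hydroxy-3-methoxy-5-[(2-methylbut-3-yn-2-yl)oxy]phenyl}-4H-chromen-4-one | COc1cc(-c2coc3cc(O)ccc3c2=O)cc(OC(C)(C)C#C)c1O | intermediate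
13 | 7-hydroxy-3-(8-hydroxy-7-methoxy-2,2-dimethyl-2H-chromen-5-yl)-4H-chromen-4-one | COc1cc(-c2coc3cc(O)ccc3c2=O)c2c(c1O)OC(C)(C)C=C2 | target

**Totals**
Total step count: 6.
Longest linear sequence: 4 steps (1 → 2 → 3 → 10 → 13, or 4 → 5 → 7 → 10 → 13).

**Three steps most likely to fail, with fallbacks**

First, step 6. Unconsumed DMF-DMA can O-methylate the acidic 7-OH once the temperature is raised, and the liberated dimethylamine can reopen the pyranone at 140 °C. The fallback uncouples the two ring closures and inverts their order. It sets out from 10. Heating 10 alone (PhNEt2, 140 °C, no C1 reagent present) runs the propargyl Claisen/[1,5]-H/oxa-6π sequence first and gives 1-(2,4-dihydroxyphenyl)-2-(8-hydroxy-7-methoxy-2,2-dimethyl-2H-chromen-5-yl)ethan-1-one F1. F1 with DMF-DMA in THF at 60 °C gives (E)-1-(2,4-dihydroxyphenyl)-3-(dimethylamino)-2-(8-hydroxy-7-methoxy-2,2-dimethyl-2H-chromen-5-yl)prop-2-en-1-one F2, which closes to the chromone with loss of dimethylamine below 65 °C. The fallback comes back to the route at 13.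

Second, step 5. The carbanion of the electron-rich, ortho-substituted N,P-acetal 7 may form or add sluggishly. The fallback joins the two aryl units by aldol condensation and oxidative 1,2-aryl migration instead of olefination/hydrolysis. It sets out from 3. Commercial 2,4-dihydroxyacetophenone (MOMCl, K2CO3, acetone) gives 1-[2-hydroxy-4-(methoxymethoxy)phenyl]ethan-1-one F3. Claisen–Schmidt condensation of F3 with 3 (KOH, EtOH, rt) gives (E)-1-[2-hydroxy-4-(methoxymethoxy)phenyl]-3-{3-methoxy-4-(methoxymethoxy)-5-[(2-methylbut-3-yn-2-yl)oxy]phenyl}prop-2-en-1-one F4. Tl(NO3)3·3H2O (1.1 equiv) in MeOH/CH(OMe)3 at 0 °C → rt effects the oxidative 1,2-aryl shift to 1-[2-hydroxy-4-(methoxymethoxy)phenyl]-3,3-dimethoxy-2-{3-methoxy-4-(methoxymethoxy)-5-[(2-methylbut-3-yn-2-yl)oxy]phenyl}propan-1-one F5. 10 % HCl in MeOH at 50 °C then closes the pyranone and removes both MOM groups. The fallback comes back to the route at 12, which is isolated here and carried on by the 140 °C part of step 6. The terminal alkyne is a known liability toward Tl(III), so this fallback is itself not risk-free.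

Third, step 1. Mono-alkylation may give some 3-O-MOM isomer or bis-ether. The fallback inverts the order of O-functionalisation and relies on dianion nucleophilicity instead of monoanion acidity. It sets out from 1. NaH (2.1 equiv) in DMF forms the dianion, whose 3-phenoxide (not conjugated to CHO and less hindered) is the more nucleophilic and takes 3-chloro-3-methylbut-1-yne (CuI cat.) to give 4-hydroxy-3-methoxy-5-[(2-methylbut-3-yn-2-yl)oxy]benzaldehyde F6. MOMCl/i-Pr2NEt on the remaining OH of F6 comes back to the route at 3.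

**Further compounds**
F1 | step 6 | 1-(2,4-dihydroxyphenyl)-2-(8-hydroxy-7-methoxy-2,2-dimethyl-2H-chromen-5-yl)ethan-1-one | COc1cc(CC(=O)c2ccc(O)cc2O)c2c(c1O)OC(C)(C)C=C2
F2 | step 6 | (E)-1-(2,4-dihydroxyphenyl)-3-(dimethylamino)-2-(8-hydroxy-7-methoxy-2,2-dimethyl-2H-chromen-5-yl)prop-2-en-1-one | COc1cc(/C(=C\N(C)C)C(=O)c2ccc(O)cc2O)c2c(c1O)OC(C)(C)C=C2
F3 | step 5 | 1-[2-hydroxy-4-(methoxymethoxy)phenyl]ethan-1-one | CC(=O)c1ccc(OCOC)cc1O
F4 | step 5 | (E)-1-[2-hydroxy-4-(methoxymethoxy)phenyl]-3-{3-methoxy-4-(methoxymethoxy)-5-[(2-methylbut-3-yn-2-yl)oxy]phenyl}prop-2-en-1-one | COCOc1ccc(C(=O)/C=C/c2cc(OC)c(OCOC)c(OC(C)(C)C#C)c2)c(O)c1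
F5 | step 5 | 1-[2-hydroxy-4-(methoxymethoxy)phenyl]-3,3-dimethoxy-2-{3-methoxy-4-(methoxymethoxy)-5-[(2-methylbut-3-yn-2-yl)oxy]phenyl}propan-1-one (racemic) | COCOc1ccc(C(=O)C(C(OC)OC)c2cc(OC)c(OCOC)c(OC(C)(C)C#C)c2)c(O)c1
F6 | step 1 | 4-hydroxy-3-methoxy-5-[(2-methylbut-3-yn-2-yl)oxy]benzaldehyde | COc1cc(C=O)cc(OC(C)(C)C#C)c1O
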